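All runs come from a simulation for substances that don't exist, noise included.

Our closed, stirred vessel holds substrate, coupling partner and free catalyst, and one pass of the proposed catalyst round spends one coupling partner for each product.

| setting | ash | maple | flask |
|---|---|---|---|
| substrate | 14 mM | 14 mM | 14 mM |
| coupling partner | 0.60 equiv | 0.30 equiv | 0.600 equiv |
| free catalyst | 2.5 mol% | 2.5 mol% | 2.5 mol% |
| temperature | 5 °C | 0 °C | 5 °C |
| remark | the very flask that is asked about, followed so far | run made earlier |  |
| time |  |  | 3.0 d |

- ash (time / h: product / %, substrate / %): 6.00: 58.9, 37.4; 10.0: 59.7, 35.5; 20.0: 60.6, 36.5; 40.0: 61.1, 38.6; 72.0: 59.2, 37.4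
- maple (time / h: product / %, substrate / %): 0.333: 10.7, 86.7; 1.00: 26.2, 70.6; 2.00: 30.1, 67.2; 3.00: 28.9, 66.2; 4.00: 30.0, 67.1

(each reading ± 1 percentage point)

- product that was removed still counts
- what may be going on: substrate + free catalyst -> catalyst intermediate A; coupling partner + catalyst intermediate A <-> catalyst intermediate B; catalyst intermediate B -> by-product + catalyst intermediate C; catalyst intermediate C -> catalyst intermediate D; catalyst intermediate D -> free catalyst + product; free catalyst -> spent catalyst
- additions bring no volume worth counting

- product, in percent of the substrate first charged, at 3.0 d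
- what to do for the largest gain in product; "none" if nothing gains more than 2 percentage points (Thursday's / Sunday's / Friday's / Wednesday's / Tuesday's / none)
- product present, with what was taken out counted in, in percent of the substrate first charged, after Friday's
- product present, with what was taken out counted in, in percent of the substrate first charged, after Wednesday's

- Thursday's: at 3.0 d take out 90% of the product then present, then wait 40 h
- Sunday's: at 3.0 d raise the temperature by 25 K, then wait 40 h
- Friday's: change nothing and wait 40 h more
- Wednesday's: at 3.0 d add coupling partner, 100% of the amount charged, then wait 40 h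
- Tuesday's: at 3.0 d add free catalyst, 100% of the amount charged, then wait 40 h

We take this one-to-one count as the zero of the scale. Let e be the equivalents of coupling partner. We define the partner ceiling c as the smaller of e and one equivalent, written in percent of the substrate charged; for the asked flask c is 60.0%, and the coupling partner is the limiting reagent. The readings support the count. The maple run reads 30.0% at 0.30 equiv, a ratio of 1.00, and the ash run reads 59.2% at 0.60 equiv, a ratio of 0.987, with 37.4% of the substrate still present.

Now we turn the settings by hand. Waiting leaves c where it is, and the ash product already reads 58.9% at 6.00 h and 59.2% at 72.0 h. Taking out product returns no coupling partner, so c stays. A rise of 25 K changes rates, and more catalyst changes rates too, but c contains no rate. Adding coupling partner takes e to 1.20, past one equivalent, so substrate becomes the limit and c rises to 100%. We therefore reckon 60.0% now and after waiting, and choose Wednesday's for a gain of 40 percentage points. The 40 h allowed is longer than the 6.00 h of the first ash reading.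

The forecast gives 60% (59% to 61%) now, 60% (59% to 61.2%) after Friday's, and Wednesday's as the move, reaching 95% (85% to 100%), on the ground that “The flask has therefore run out of partner and is not at equilibrium”. Our ceiling after Wednesday's lies 5 points above the forecast's central figure for that move.

The flask gives 60.0% at 3.0 d, 60.0% after Friday's, and 100% after Wednesday's, a gain of 40 points; Thursday's, Sunday's, Tuesday's and Friday's each gain 0 points.

    substrate + free catalyst → catalyst intermediate A (k = 5.40 M⁻¹ s⁻¹, Ea = 38.0 kJ mol⁻¹)
    coupling partner + catalyst intermediate A ⇌ catalyst intermediate B (K = 150 M⁻¹, k = 11.0 M⁻¹ s⁻¹, Ea = 36.0 kJ mol⁻¹, ΔH = 31.0 kJ mol⁻¹)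
    catalyst intermediate B → by-product + catalyst intermediate C (k = 0.0900 s⁻¹, Ea = 65.0 kJ mol⁻¹)
    catalyst intermediate C → catalyst intermediate D (k = 0.0170 s⁻¹, Ea = 84.0 kJ mol⁻¹)
    catalyst intermediate D → free catalyst + product (k = 0.490 s⁻¹, Ea = 71.0 kJ mol⁻¹)
    free catalyst → spent catalyst (k = 3.80 × 10⁻⁷ s⁻¹, Ea = 97.0 kJ mol⁻¹)
    (constants at 5 °C)

The ceiling of 60.0% stands beside the 60.0% of this flask. For a neighbouring flask with 0.150 equiv of coupling partner, c is 15.0%, and that flask gives 15.0% with 83% of its substrate still there, unbound. The asked flask has come to rest, with 0% of its coupling partner free at 72.0 h. At ten times that time, 720 h, it holds 60.0% product and 37.5% substrate, with catalyst intermediate A at >99.9% of the catalyst charged and spent catalyst at 0.0197%.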